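**Assumption:** the target SMILES has no stereocentre and no stereogenic double bond, so "single enantiomer" needs no stereocontrol; intermediates 5 and 6 are racemic and their one stereocentre is erased in step 3.

## Retrosynthetic overview

1. C5–prenyl: installed last by Suzuki–Miyaura coupling on a C5 bromide carried in from 4-bromoresorcinol; the pivalate on the aryl phenol is removed in the same pot.
2. Furan ring (the only ring made): closed by C–O bond formation. One dehydrative operation on an open-chain acyloin makes both C3–OMe and O1–C2 (key step).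
3. Acyloin: the aryl–C3 bond comes from hydroxyalkylation of 4-bromoresorcinol with an arylglyoxal made from O-pivaloyl paeonol.
4. Both benzene rings are bought. The pivalate keeps the paeonol oxygen from attacking C3 itself, which would lead to a benzofuro[3,2-b]benzofuran.

## Route

Step 1
Reactants: 1 paeonol, 1-(2-hydroxy-4-methoxyphenyl)ethan-1-one
Product: 2 2-acetyl-5-methoxyphenyl pivalate
Conditions: PivCl (1.2 equiv), Et3N (1.5 equiv), DMAP (5 mol%), CH2Cl2, 0 °C → rt
Reagents that add atoms: pivaloyl chloride, CC(C)(C)C(Cl)=O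
Why: DMAP-catalysed O-acylation of the chelated phenol gives an ester that survives oxidation and acid and blocks this oxygen as an internal nucleophile in steps 2–3.

Step 2
Reactants: 2 2-acetyl-5-methoxyphenyl pivalate; 3 4-bromoresorcinol (4-bromobenzene-1,3-diol)
Product: 5 2-[2-(5-bromo-2,4-dihydroxyphenyl)-2-hydroxyacetyl]-5-methoxyphenyl pivalate (racemic acyloin, drawn open-chain), via 2-(2,2-dihydroxyacetyl)-5-methoxyphenyl pivalate 4 (not isolated)
Conditions: SeO2 (1.05 equiv), 1,4-dioxane/H2O (20:1), 100 °C; filter (Celite), aqueous wash, concentrate; then 3 (1.0 equiv), EtOH/H2O (1:1), 40 °C, no acid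
Reagents that add atoms: selenium dioxide, O=[Se]=O; water, O
Why: Riley oxidation gives the arylglyoxal hydrate, whose aldehyde carbon undergoes uncatalysed Friedel–Crafts hydroxyalkylation at C6 of 3 (para to one OH, ortho to the other, C2 being flanked on both sides); running it without acid or methanol means no free 3 is present when the C3 cation is generated in step 3, and the new stereocentre is racemic and removed there.

Step 3
Reactants: 5 2-[2-(5-bromo-2,4-dihydroxyphenyl)-2-hydroxyacetyl]-5-methoxyphenyl pivalate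
Product: 7 2-(5-bromo-6-hydroxy-3-methoxy-1-benzofuran-2-yl)-5-methoxyphenyl pivalate, via 2-[2-(5-bromo-2,4-dihydroxyphenyl)-2-methoxyacetyl]-5-methoxyphenyl pivalate 6 (not isolated)
Conditions: CSA (10 mol%), HC(OMe)3 (2 equiv), MeOH (0.05 M), rt then 45 °C, N2
Reagents that add atoms: methanol, CO (trimethyl orthoformate, COC(OC)OC, only scavenges water and feeds the same methanol pool)
Why: Proposed new method: dehydrative methoxy-annulation of an o-hydroxyaryl acyloin – acid ionises the C3 carbinol to a cation stabilised by the para- and ortho-oxygens of the bromoresorcinol ring (keto-quinone-methide), solvent methanol captures it (C3–OMe, giving 6), and the ortho phenol then adds to the aryl ketone (5-exo-trig hemiketal) and loses water through the C2 oxocarbenium to give the aromatic furan (O1–C2), with orthoformate keeping water out so that any 3-hydroxy/3-oxo shunt product is also drawn to the enol ether; the closest known chemistry is the acid-catalysed cyclodehydration of o-hydroxybenzyl ketones to 2-arylbenzofurans and the arylglyoxal/phenol/amide three-component benzofuran synthesis, and to my knowledge neither has been run with an alcohol as the C3 nucleophile; no stereocentre remains.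

Step 4
Reactants: 7 2-(5-bromo-6-hydroxy-3-methoxy-1-benzofuran-2-yl)-5-methoxyphenyl pivalate; 8 prenylboronic acid pinacol ester, 4,4,5,5-tetramethyl-2-(3-methylbut-2-en-1-yl)-1,3,2-dioxaborolane
Product: 10 2-(2-hydroxy-4-methoxyphenyl)-3-methoxy-5-(3-methylbut-2-en-1-yl)-1-benzofuran-6-ol, via 2-[6-hydroxy-3-methoxy-5-(3-methylbut-2-en-1-yl)-1-benzofuran-2-yl]-5-methoxyphenyl pivalate 9 (not isolated)
Conditions: tBuXPhos Pd G3 (4 mol%), K3PO4 (aq, 3 equiv), MeCN, 60 °C; then KOH (5 equiv), MeOH, 40 °C, degassed; 1 M HCl to pH 5, 0 °C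
Reagents that add atoms: none
Why: Suzuki–Miyaura sp2–sp3 coupling in which the bulky di-tert-butyl biarylphosphine directs the 3,3-disubstituted allylboronate to couple at its α-carbon (linear prenyl), followed by saponification of the aryl pivalate; the enol ether, aryl methyl ether and prenyl alkene are inert to base and no stereocentre is formed.

## Compound list

1 | paeonol, 1-(2-hydroxy-4-methoxyphenyl)ethan-1-one | CC(=O)c1ccc(OC)cc1O | starting material
2 | 2-acetyl-5-methoxyphenyl pivalate | CC(=O)c1ccc(OC)cc1OC(=O)C(C)(C)C | intermediate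
3 | 4-bromoresorcinol, 4-bromobenzene-1,3-diol | Oc1ccc(Br)c(O)c1 | starting material
4 | 2-(2,2-dihydroxyacetyl)-5-methoxyphenyl pivalate (arylglyoxal hydrate) | COc1ccc(C(=O)C(O)O)c(OC(=O)C(C)(C)C)c1 | intermediate
5 | 2-[2-(5-bromo-2,4-dihydroxyphenyl)-2-hydroxyacetyl]-5-methoxyphenyl pivalate (racemic) | COc1ccc(C(=O)C(O)c2cc(Br)c(O)cc2O)c(OC(=O)C(C)(C)C)c1 | intermediate
6 | 2-[2-(5-bromo-2,4-dihydroxyphenyl)-2-methoxyacetyl]-5-methoxyphenyl pivalate (racemic) | COc1ccc(C(=O)C(OC)c2cc(Br)c(O)cc2O)c(OC(=O)C(C)(C)C)c1 | intermediate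
7 | 2-(5-bromo-6-hydroxy-3-methoxy-1-benzofuran-2-yl)-5-methoxyphenyl pivalate | COc1ccc(-c2oc3cc(O)c(Br)cc3c2OC)c(OC(=O)C(C)(C)C)c1 | intermediate
8 | prenylboronic acid pinacol ester | CC(C)=CCB1OC(C)(C)C(C)(C)O1 | starting material
9 | 2-[6-hydroxy-3-methoxy-5-(3-methylbut-2-en-1-yl)-1-benzofuran-2-yl]-5-methoxyphenyl pivalate | COc1ccc(-c2oc3cc(O)c(CC=C(C)C)cc3c2OC)c(OC(=O)C(C)(C)C)c1 | intermediate
10 | 2-(2-hydroxy-4-methoxyphenyl)-3-methoxy-5-(3-methylbut-2-en-1-yl)-1-benzofuran-6-ol | COc1ccc(-c2oc3cc(O)c(CC=C(C)C)cc3c2OC)c(O)c1 | target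

## Step count and risks

Total step count: 4 (isolated: 2, 5, 7, 10; steps 2 and 4 each telescope two transformations).
Longest linear sequence: 4 steps, from paeonol.

**Step 3 (the proposed new step).** The hemiketal may dehydrate before methanol capture, giving the 3-oxo (coumaranone) form, which etherifies only slowly; the acyloin may also shift. The fallback uses known chemistry and sets out from 5. Catalytic TsOH in MeCN without alcohol cyclodehydrates 5 to 2-(5-bromo-6-hydroxy-3-oxo-2,3-dihydro-1-benzofuran-2-yl)-5-methoxyphenyl pivalate F1. TIPSCl/imidazole in DMF caps the C6 phenol to give 2-[5-bromo-3-oxo-6-(triisopropylsilyloxy)-2,3-dihydro-1-benzofuran-2-yl]-5-methoxyphenyl pivalate F2. K2CO3/Me2SO4 in acetone O-methylates the enolate (aromatisation favours O over C) to 2-[5-bromo-3-methoxy-6-(triisopropylsilyloxy)-1-benzofuran-2-yl]-5-methoxyphenyl pivalate F3. TBAF/AcOH in THF removes the silyl group, and the sequence comes back to the route at 7.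

**Step 2.** Selenium(IV) carry-over can attack the electron-rich resorcinol, 5 can be arylated a second time by 3 (diarylmethane), or the uncatalysed addition may be sluggish. The fallback sets out from 2. SeO2 oxidation followed by HC(OMe)3/MeOH/TsOH gives the keto acetal 2-(2,2-dimethoxyacetyl)-5-methoxyphenyl pivalate F4, which can be purified free of selenium. BF3·OEt2 in MeCN at −20 °C ionises it to an oxocarbenium that alkylates 3 at C6, so the methoxy group is already on C3 and no free benzylic alcohol is exposed. This comes back to the route at 6, which the CSA stage of step 3 closes to 7.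

**Step 4.** Risks are γ-attack (reverse prenyl isomer), slow oxidative addition next to the phenoxide, and protodebromination. The fallback sets out from 7. Suzuki coupling with allylboronic acid pinacol ester (Pd(dppf)Cl2, K2CO3, dioxane/H2O), which has no α/γ ambiguity, gives 2-[6-hydroxy-3-methoxy-5-(prop-2-en-1-yl)-1-benzofuran-2-yl]-5-methoxyphenyl pivalate F5. Cross-metathesis with 2-methyl-2-butene (Grubbs II, CH2Cl2, 40 °C) converts allyl to prenyl and comes back to the route at 9, which is saponified to 10 as in step 4.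

## Further compounds

F1 | step 3 | 2-(5-bromo-6-hydroxy-3-oxo-2,3-dihydro-1-benzofuran-2-yl)-5-methoxyphenyl pivalate (racemic) | COc1ccc(C2Oc3cc(O)c(Br)cc3C2=O)c(OC(=O)C(C)(C)C)c1
F2 | step 3 | 2-[5-bromo-3-oxo-6-(triisopropylsilyloxy)-2,3-dihydro-1-benzofuran-2-yl]-5-methoxyphenyl pivalate (racemic) | COc1ccc(C2Oc3cc(O[Si](C(C)C)(C(C)C)C(C)C)c(Br)cc3C2=O)c(OC(=O)C(C)(C)C)c1
F3 | step 3 | 2-[5-bromo-3-methoxy-6-(triisopropylsilyloxy)-1-benzofuran-2-yl]-5-methoxyphenyl pivalate | COc1ccc(-c2oc3cc(O[Si](C(C)C)(C(C)C)C(C)C)c(Br)cc3c2OC)c(OC(=O)C(C)(C)C)c1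
F4 | step 2 | 2-(2,2-dimethoxyacetyl)-5-methoxyphenyl pivalate | COC(OC)C(=O)c1ccc(OC)cc1OC(=O)C(C)(C)C
F5 | step 4 | 2-[6-hydroxy-3-methoxy-5-(prop-2-en-1-yl)-1-benzofuran-2-yl]-5-methoxyphenyl pivalate | COc1ccc(-c2oc3cc(O)c(CC=C)cc3c2OC)c(OC(=O)C(C)(C)C)c1
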